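The ten-membered carbocycle C1–C10 is disconnected at C5–C6. Because C6 is the β-carbon of a C11 carbonyl (through C7), the atoms C11, C7 and C6 are tied into a cyclopropanol: this stores the C7 stereocentre, hides a C6 carbanion equivalent and, on opening, returns C11 as the ketone that is later methylenated. In a single operation palladium joins this homoenolate carbon to the C5 alkenyl iodide, closing the ring with the C3/C6-trans C4=C5 olefin. The cyclisation substrate is an open chain with the (Z)-iodoalkene at C4=C5, the (E)-C1=C10 olefin, ether-protected C9, C14, C15 and C12 oxygens and a free trans-1,2-disubstituted cyclopropanol.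

Key step: step 11

Numbering: germacrane numbering is used throughout (ring C1–C10; C11 on C7 with C12 = CH2O and C13 = exocyclic CH2; C14 on C10; C15 on C4). Primed locants belong to the hydroxy acid.

Remarks on the chemistry:
- Across C4=C5 the ring carbons C3 and C6 are trans in every ring compound. Because C15 carries oxygen, the CIP descriptor of this bond is Z (it would be E with a C15 methyl group).
- The alkoxide-directed Kulinkovich reaction gives the 1,2-trans-dialkyl cyclopropanol, so 18 and 19 are drawn with the C11 hydroxyl cis to the C8 chain. C11 becomes trigonal in step 11, so this has no consequence.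
- Compound 12 is the (−)-methoxyborane derived from (+)-α-pinene.

Assumption: the directed Kulinkovich reaction is taken to follow the bicyclic titanacycle model (alkenyl substituent on C9 exo), which leads from the (9S)-alcohol to the required configuration at C7.

**Route**

Step 1
Reactants: 1 propargyl alcohol; 2 [2-(1,3-dioxan-2-yl)ethyl]magnesium bromide
Product: 3 (Z)-2-[2-(1,3-dioxan-2-yl)ethyl]-3-iodoprop-2-en-1-ol
Conditions: 2 (3 equiv), CuI (10 mol %), THF, −20 °C → rt; then I2, −78 → 0 °C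
Reagents that add atoms: iodine, II
Why: Copper-catalysed anti-carbomagnesiation of the propargylic magnesium alkoxide places the alkyl group on C4 and a chelated alkenylmagnesium on C5 cis to the CH2O group, and iodinolysis with retention should leave iodine trans to the C3 chain.

Step 2
Reactants: 3 (Z)-2-[2-(1,3-dioxan-2-yl)ethyl]-3-iodoprop-2-en-1-ol
Product: 4 tert-butyl{[(Z)-2-[2-(1,3-dioxan-2-yl)ethyl]-3-iodoprop-2-en-1-yl]oxy}diphenylsilane
Conditions: TBDPSCl, imidazole, CH2Cl2, 0 °C → rt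
Reagents that add atoms: tert-butyl(chloro)diphenylsilane, CC(C)(C)[Si](Cl)(c1ccccc1)c1ccccc1
Why: Silylation of a primary allylic alcohol with a silyl chloride and imidazole is routine and leaves the acetal and the alkenyl iodide untouched.

Step 3
Reactants: 4 tert-butyl{[(Z)-2-[2-(1,3-dioxan-2-yl)ethyl]-3-iodoprop-2-en-1-yl]oxy}diphenylsilane
Product: 5 (Z)-4-[(tert-butyldiphenylsilyloxy)methyl]-5-iodopent-4-enal
Conditions: 2 M HCl, THF, 40 °C
Reagents that add atoms: water, O
Why: Acid-catalysed acetal hydrolysis frees the C1 aldehyde, while the TBDPS ether tolerates dilute aqueous acid and the alkenyl iodide is inert.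

Step 4
Reactants: 5 (Z)-4-[(tert-butyldiphenylsilyloxy)methyl]-5-iodopent-4-enal; 6 4-methoxybenzyl alcohol; 7 ethyl 2-(diethoxyphosphoryl)acrylate
Product: 9 ethyl (2E,6Z)-6-[(tert-butyldiphenylsilyloxy)methyl]-7-iodo-2-[(4-methoxybenzyloxy)methyl]hepta-2,6-dienoate, via sodium phosphonate carbanion 8 (not isolated)
Conditions: NaH, THF, 0 °C (6, then 7 dropwise); then 5, 0 °C → rt
Reagents that add atoms: none
Why: Tandem oxa-Michael addition/Horner–Wadsworth–Emmons olefination, in which the alkoxide of 6 adds to vinylphosphonate 7 to give the stabilised carbanion 8 that olefinates 5; reversible adduct formation should favour the ester trans to the alkyl chain, and any (2Z)-isomer is removed by chromatography.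

Step 5
Reactants: 9 ethyl (2E,6Z)-6-[(tert-butyldiphenylsilyloxy)methyl]-7-iodo-2-[(4-methoxybenzyloxy)methyl]hepta-2,6-dienoate
Product: 10 (2Z,6Z)-6-[(tert-butyldiphenylsilyloxy)methyl]-7-iodo-2-[(4-methoxybenzyloxy)methyl]hepta-2,6-dien-1-ol (olefin geometry unchanged; the descriptor changes with CIP priority)
Conditions: iBu2AlH, CH2Cl2, −78 °C; aq. potassium sodium tartrate
Reagents that add atoms: none
Why: 1,2-Reduction of the conjugated ester by iBu2AlH at low temperature gives the allylic alcohol and spares the alkenyl iodide and the silyl and PMB ethers.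

Step 6
Reactants: 10 (2Z,6Z)-6-[(tert-butyldiphenylsilyloxy)methyl]-7-iodo-2-[(4-methoxybenzyloxy)methyl]hepta-2,6-dien-1-ol
Product: 11 (2E,6Z)-6-[(tert-butyldiphenylsilyloxy)methyl]-7-iodo-2-[(4-methoxybenzyloxy)methyl]hepta-2,6-dienal
Conditions: MnO2, CH2Cl2, rt
Reagents that add atoms: none
Why: MnO2 oxidises the allylic alcohol chemoselectively to the 2-substituted enal, whose formyl group stays trans to the chain.

Step 7
Reactants: 11 (2E,6Z)-6-[(tert-butyldiphenylsilyloxy)methyl]-7-iodo-2-[(4-methoxybenzyloxy)methyl]hepta-2,6-dienal; 12 (−)-B-methoxydiisopinocampheylborane; 13 allylmagnesium bromide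
Product: 15 (4S,5E,9Z)-9-[(tert-butyldiphenylsilyloxy)methyl]-10-iodo-5-[(4-methoxybenzyloxy)methyl]deca-1,5,9-trien-4-ol, via B-allyldiisopinocampheylborane 14 (not isolated)
Conditions: 12, 13, Et2O, −78 °C → rt; then 11, −78 °C; NaOH, H2O2, 0 °C → rt
Reagents that add atoms: none
Why: Brown allylation, in which allylborane 14 adds through a chair six-membered transition state and the isopinocampheyl groups from (+)-α-pinene direct attack to the aldehyde face that gives the (S)-carbinol at C9, the sense observed for aldehydes whose substituent outranks allyl.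

Step 8
Reactants: 16 ethyl glycolate
Product: 17 ethyl 2-(tert-butyldimethylsilyloxy)acetate
Conditions: TBSCl, imidazole, DMF, 0 °C → rt
Reagents that add atoms: tert-butyl(chloro)dimethylsilane, CC(C)(C)[Si](C)(C)Cl
Why: Routine silylation of a primary alcohol gives the ester partner for the cyclopropanation.

Step 9
Reactants: 15 (4S,5E,9Z)-9-[(tert-butyldiphenylsilyloxy)methyl]-10-iodo-5-[(4-methoxybenzyloxy)methyl]deca-1,5,9-trien-4-ol; 17 ethyl 2-(tert-butyldimethylsilyloxy)acetate
Product: 18 (1R,2S)-1-[(tert-butyldimethylsilyloxy)methyl]-2-[(2S,3E,7Z)-7-[(tert-butyldiphenylsilyloxy)methyl]-2-hydroxy-8-iodo-3-[(4-methoxybenzyloxy)methyl]octa-3,7-dien-1-yl]cyclopropan-1-ol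
Conditions: 17 (2.5 equiv), ClTi(OiPr)3, c-C6H11MgCl (slow addition), THF, rt
Reagents that add atoms: none
Why: Kulinkovich hydroxycyclopropanation in the olefin-exchange mode directed by the homoallylic alkoxide: the titanium-bound C9 oxygen should deliver the metal to one face of the C6=C7 alkene through an oxatitanabicyclo[3.1.0]hexane with the alkenyl substituent on C9 exo, and acylation by 17 then ring closure with retention at C7 should give the trans-1,2-dialkylcyclopropanol with C7 set, while the trisubstituted alkenes do not exchange.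

Step 10
Reactants: 18 (1R,2S)-1-[(tert-butyldimethylsilyloxy)methyl]-2-[(2S,3E,7Z)-7-[(tert-butyldiphenylsilyloxy)methyl]-2-hydroxy-8-iodo-3-[(4-methoxybenzyloxy)methyl]octa-3,7-dien-1-yl]cyclopropan-1-ol
Product: 19 (1R,2S)-1-[(tert-butyldimethylsilyloxy)methyl]-2-[(2S,3E,7Z)-7-[(tert-butyldiphenylsilyloxy)methyl]-8-iodo-3-[(4-methoxybenzyloxy)methyl]-2-(triethylsilyloxy)octa-3,7-dien-1-yl]cyclopropan-1-ol
Conditions: TESCl (1.1 equiv), imidazole, CH2Cl2, −20 → 0 °C
Reagents that add atoms: chlorotriethylsilane, CC[Si](Cl)(CC)CC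
Why: Silyl chloride/imidazole silylation should take the secondary allylic hydroxyl much faster than the tertiary cyclopropanol, which must stay free for step 11.

Step 11
Reactants: 19 (1R,2S)-1-[(tert-butyldimethylsilyloxy)methyl]-2-[(2S,3E,7Z)-7-[(tert-butyldiphenylsilyloxy)methyl]-8-iodo-3-[(4-methoxybenzyloxy)methyl]-2-(triethylsilyloxy)octa-3,7-dien-1-yl]cyclopropan-1-ol
Product: 20 (7R,9S,1(10)E,4Z)-12-(tert-butyldimethylsilyloxy)-15-(tert-butyldiphenylsilyloxy)-14-(4-methoxybenzyloxy)-9-(triethylsilyloxy)-13-norgermacra-1(10),4-dien-11-one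
Conditions: Pd(OAc)2 (15 mol %), XPhos (30 mol %), Cs2CO3, toluene, 80 °C, slow addition of 19 (final 1 mM)
Reagents that add atoms: none
Why: Proposed new method: oxidative addition of the C5–I bond to zerovalent palladium (formed from Pd(OAc)2 and XPhos) gives an alkenylpalladium iodide; carbonate-assisted exchange of iodide for the cyclopropanol oxygen and β-carbon elimination of the C11–C6 bond give a primary alkylpalladium ketone homoenolate, and C(sp2)–C(sp3) reductive elimination forms C5–C6. The closest known reaction is the intermolecular palladium-catalysed ring-opening cross-coupling of cyclopropanols with aryl and alkenyl halides; a ring-forming version has not been described. The ten-membered ring is closed by reductive elimination from an eleven-membered palladacycle, with both olefin carbons C4 and C5 inside the ring; no stereocentre is created, C7 and C9 are carried through, and the alkene geometry is retained so that C3 and C6 are trans across C4=C5. The step needs cleavage of C11–C6 instead of C11–C7 (palladium prefers the unsubstituted CH2 terminus), reductive elimination faster than β-hydride elimination to the α-methylene ketone (bulky biaryl phosphine) and no epimerisation at C7 (insoluble carbonate, short heating). Small-ring Heck pathways are excluded because palladium on C5 is trans to the C3 tether, zerovalent palladium meets only ethers at the allylic positions C9, C14 and C15, and slow addition at high dilution suppresses intermolecular coupling.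

Step 12
Reactants: 20 (7R,9S,1(10)E,4Z)-12-(tert-butyldimethylsilyloxy)-15-(tert-butyldiphenylsilyloxy)-14-(4-methoxybenzyloxy)-9-(triethylsilyloxy)-13-norgermacra-1(10),4-dien-11-one
Product: 21 (7R,9S,1(10)E,4Z)-12-(tert-butyldimethylsilyloxy)-15-(tert-butyldiphenylsilyloxy)-14-(4-methoxybenzyloxy)-9-(triethylsilyloxy)germacra-1(10),4,11(13)-triene
Conditions: Cp2Ti(μ-Cl)(μ-CH2)AlMe2, pyridine, THF/toluene, −40 → 0 °C
Reagents that add atoms: Tebbe reagent Cp2Ti(μ-Cl)(μ-CH2)AlMe2, C[Al-]1(C)C[Ti](C2C=CC=C2)(C2C=CC=C2)[Cl+]1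
Why: Tebbe methylenation uses a non-basic titanium methylidene, so the ketone should become the 1,1-disubstituted alkene without enolisation at C7 and with the silyl and PMB ethers intact.

Step 13
Reactants: 21 (7R,9S,1(10)E,4Z)-12-(tert-butyldimethylsilyloxy)-15-(tert-butyldiphenylsilyloxy)-14-(4-methoxybenzyloxy)-9-(triethylsilyloxy)germacra-1(10),4,11(13)-triene
Product: 22 (7R,9S,1(10)E,4Z)-12-(tert-butyldimethylsilyloxy)-15-(tert-butyldiphenylsilyloxy)-9-(triethylsilyloxy)germacra-1(10),4,11(13)-trien-14-ol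
Conditions: DDQ, CH2Cl2/NaH2PO4–Na2HPO4 buffer (pH 7), 0 °C
Reagents that add atoms: none
Why: Oxidative PMB ether cleavage by DDQ in buffered wet dichloromethane frees the C14 hydroxyl and leaves the silyl ethers and isolated alkenes untouched.

Step 14
Reactants: 23 (R)-4-benzyl-3-propionyloxazolidin-2-one; 24 acetaldehyde
Product: 26 (R)-4-benzyl-3-[(2R,3S)-3-hydroxy-2-methylbutanoyl]oxazolidin-2-one, via dibutylboron (Z)-enolate 25 (not isolated)
Conditions: Bu2BOTf, iPr2NEt, CH2Cl2, −78 → 0 °C; 24, −78 → 0 °C; then NaH2PO4–Na2HPO4 buffer (pH 7), MeOH, H2O2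
Reagents that add atoms: none
Why: Evans syn-aldol reaction, in which the (Z)-boron enolate 25 reacts through a chair Zimmerman–Traxler transition state and the (R)-benzyl auxiliary shields one enolate face, setting C2′ (R) and C3′ (S).

Step 15
Reactants: 26 (R)-4-benzyl-3-[(2R,3S)-3-hydroxy-2-methylbutanoyl]oxazolidin-2-one
Product: 27 (R)-4-benzyl-3-[(2R,3S)-3-(tert-butyldimethylsilyloxy)-2-methylbutanoyl]oxazolidin-2-one
Conditions: TBSOTf, 2,6-lutidine, CH2Cl2, 0 °C
Reagents that add atoms: tert-butyldimethylsilyl triflate, CC(C)(C)[Si](C)(C)OS(=O)(=O)C(F)(F)F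
Why: Silyl triflate with a hindered pyridine base silylates the secondary aldol hydroxyl without retro-aldol cleavage.

Step 16
Reactants: 27 (R)-4-benzyl-3-[(2R,3S)-3-(tert-butyldimethylsilyloxy)-2-methylbutanoyl]oxazolidin-2-one
Product: 28 (2R,3S)-3-(tert-butyldimethylsilyloxy)-2-methylbutanoic acid
Conditions: LiOH, H2O2, THF/H2O, 0 °C; Na2SO3
Reagents that add atoms: hydrogen peroxide (as lithium hydroperoxide), OO
Why: Hydroperoxide cleavage of the imide attacks the exocyclic carbonyl selectively and should not epimerise C2′.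

Step 17
Reactants: 22 (7R,9S,1(10)E,4Z)-12-(tert-butyldimethylsilyloxy)-15-(tert-butyldiphenylsilyloxy)-9-(triethylsilyloxy)germacra-1(10),4,11(13)-trien-14-ol; 28 (2R,3S)-3-(tert-butyldimethylsilyloxy)-2-methylbutanoic acid
Product: 30 (7R,9S,1(10)E,4Z)-12-(tert-butyldimethylsilyloxy)-14-[(2R,3S)-3-(tert-butyldimethylsilyloxy)-2-methylbutanoyloxy]-15-(tert-butyldiphenylsilyloxy)-9-(triethylsilyloxy)germacra-1(10),4,11(13)-triene, via O-acylisourea 29 (not isolated)
Conditions: EDC·HCl, DMAP (cat.), CH2Cl2, 0 °C → rt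
Reagents that add atoms: none
Why: Steglich esterification of the primary allylic alcohol through O-acylisourea 29 is mild enough to avoid epimerisation at C2′, and acylating C14 while C9 is still silylated avoids acyl migration between these two oxygens.

Step 18
Reactants: 30 (7R,9S,1(10)E,4Z)-12-(tert-butyldimethylsilyloxy)-14-[(2R,3S)-3-(tert-butyldimethylsilyloxy)-2-methylbutanoyloxy]-15-(tert-butyldiphenylsilyloxy)-9-(triethylsilyloxy)germacra-1(10),4,11(13)-triene
Product: 31 (7R,9S,1(10)E,4Z)-14-[(2R,3S)-3-(tert-butyldimethylsilyloxy)-2-methylbutanoyloxy]-15-(tert-butyldiphenylsilyloxy)germacra-1(10),4,11(13)-triene-9,12-diol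
Conditions: PPTS, MeOH/CH2Cl2, rt
Reagents that add atoms: none
Why: Mild acid-catalysed methanolysis should remove the secondary TES and primary TBS ethers while the hindered secondary TBS and the TBDPS ether survive, and the weak acid avoids transannular cyclisation of the 1,5-diene.

Step 19
Reactants: 31 (7R,9S,1(10)E,4Z)-14-[(2R,3S)-3-(tert-butyldimethylsilyloxy)-2-methylbutanoyloxy]-15-(tert-butyldiphenylsilyloxy)germacra-1(10),4,11(13)-triene-9,12-diol
Product: 32 (7R,9S,1(10)E,4Z)-12-acetoxy-14-[(2R,3S)-3-(tert-butyldimethylsilyloxy)-2-methylbutanoyloxy]-15-(tert-butyldiphenylsilyloxy)germacra-1(10),4,11(13)-trien-9-ol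
Conditions: AcCl (1.1 equiv), 2,4,6-collidine, CH2Cl2, −78 °C
Reagents that add atoms: acetyl chloride, CC(Cl)=O
Why: Acetyl chloride with a hindered pyridine base at low temperature should acetylate the primary allylic C12 hydroxyl selectively over the hindered secondary C9 hydroxyl.

Step 20
Reactants: 32 (7R,9S,1(10)E,4Z)-12-acetoxy-14-[(2R,3S)-3-(tert-butyldimethylsilyloxy)-2-methylbutanoyloxy]-15-(tert-butyldiphenylsilyloxy)germacra-1(10),4,11(13)-trien-9-ol
Product: 33 (7R,9S,1(10)E,4Z)-12-acetoxy-14-[(2R,3S)-3-(tert-butyldimethylsilyloxy)-2-methylbutanoyloxy]-15-(tert-butyldiphenylsilyloxy)-9-[(E)-2-methylbut-2-enoyloxy]germacra-1(10),4,11(13)-triene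
Conditions: tigloyl chloride, pyridine, DMAP, CH2Cl2, 0 °C → rt
Reagents that add atoms: tigloyl chloride, C/C=C(\C)C(Cl)=O
Why: DMAP-catalysed acylation of the secondary allylic alcohol installs the tiglate, which is the stable (E)-isomer, and pyridine as base avoids deconjugation through a vinylketene.

Step 21
Reactants: 33 (7R,9S,1(10)E,4Z)-12-acetoxy-14-[(2R,3S)-3-(tert-butyldimethylsilyloxy)-2-methylbutanoyloxy]-15-(tert-butyldiphenylsilyloxy)-9-[(E)-2-methylbut-2-enoyloxy]germacra-1(10),4,11(13)-triene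
Product: 34 (7R,9S,1(10)E,4Z)-12-acetoxy-14-[(2R,3S)-3-hydroxy-2-methylbutanoyloxy]-9-[(E)-2-methylbut-2-enoyloxy]germacra-1(10),4,11(13)-trien-15-ol
Conditions: HF·pyridine, pyridine, THF, 0 °C → rt
Reagents that add atoms: none
Why: Buffered fluoride desilylation removes the TBDPS and the remaining TBS ether without base, so the three esters should neither migrate nor hydrolyse.

Step 22
Reactants: 34 (7R,9S,1(10)E,4Z)-12-acetoxy-14-[(2R,3S)-3-hydroxy-2-methylbutanoyloxy]-9-[(E)-2-methylbut-2-enoyloxy]germacra-1(10),4,11(13)-trien-15-ol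
Product: 35 (4S,5R,7S,9S,1(10)E)-12-acetoxy-4,5-epoxy-14-[(2R,3S)-3-hydroxy-2-methylbutanoyloxy]-9-[(E)-2-methylbut-2-enoyloxy]germacra-1(10),11(13)-dien-15-ol (CNP0316239.1)
Conditions: Ti(OiPr)4, L-(+)-diethyl tartrate, tBuOOH, 4 Å molecular sieves, CH2Cl2, −20 °C
Reagents that add atoms: tert-butyl hydroperoxide, CC(C)(C)OO
Why: Sharpless asymmetric epoxidation, in which only C4=C5 belongs to an allylic alcohol and the titanium–L-(+)-tartrate complex should deliver oxygen to the face giving the (4S,5R)-epoxide (the sense that turns (E)-hex-2-en-1-ol into its (2S,3S)-epoxide), the addition being stereospecific so that C3 and C6 stay trans.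

**Compound list**

1 | propargyl alcohol (prop-2-yn-1-ol) | C#CCO | starting material
2 | [2-(1,3-dioxan-2-yl)ethyl]magnesium bromide (THF solution) | Br[Mg]CCC1OCCCO1 | starting material
3 | (Z)-2-[2-(1,3-dioxan-2-yl)ethyl]-3-iodoprop-2-en-1-ol | I/C=C(CO)/CCC1OCCCO1 | intermediate
4 | tert-butyl{[(Z)-2-[2-(1,3-dioxan-2-yl)ethyl]-3-iodoprop-2-en-1-yl]oxy}diphenylsilane | I/C=C(CO[Si](c1ccccc1)(c1ccccc1)C(C)(C)C)/CCC1OCCCO1 | intermediate
5 | (Z)-4-[(tert-butyldiphenylsilyloxy)methyl]-5-iodopent-4-enal | I/C=C(CO[Si](c1ccccc1)(c1ccccc1)C(C)(C)C)/CCC=O | intermediate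
6 | 4-methoxybenzyl alcohol | COc1ccc(CO)cc1 | starting material
7 | ethyl 2-(diethoxyphosphoryl)acrylate | C=C(C(=O)OCC)P(=O)(OCC)OCC | starting material
8 | sodium salt of ethyl 2-(diethoxyphosphoryl)-3-(4-methoxybenzyloxy)propanoate (phosphonate carbanion; not isolated) | CCOC(=O)[C-](COCc1ccc(OC)cc1)P(=O)(OCC)OCC.[Na+] | intermediate
9 | ethyl (2E,6Z)-6-[(tert-butyldiphenylsilyloxy)methyl]-7-iodo-2-[(4-methoxybenzyloxy)methyl]hepta-2,6-dienoate | CCOC(=O)/C(COCc1ccc(OC)cc1)=C/CC/C(CO[Si](c1ccccc1)(c1ccccc1)C(C)(C)C)=C/I | intermediate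
10 | (2Z,6Z)-6-[(tert-butyldiphenylsilyloxy)methyl]-7-iodo-2-[(4-methoxybenzyloxy)methyl]hepta-2,6-dien-1-ol | OC/C(COCc1ccc(OC)cc1)=C/CC/C(CO[Si](c1ccccc1)(c1ccccc1)C(C)(C)C)=C/I | intermediate
11 | (2E,6Z)-6-[(tert-butyldiphenylsilyloxy)methyl]-7-iodo-2-[(4-methoxybenzyloxy)methyl]hepta-2,6-dienal | O=C/C(COCc1ccc(OC)cc1)=C/CC/C(CO[Si](c1ccccc1)(c1ccccc1)C(C)(C)C)=C/I | intermediate
12 | (−)-B-methoxydiisopinocampheylborane (from (+)-α-pinene) | COB([C@@H]1C[C@@H]2C[C@H]([C@H]1C)C2(C)C)[C@@H]1C[C@@H]2C[C@H]([C@H]1C)C2(C)C | starting material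
13 | allylmagnesium bromide | C=CC[Mg]Br | starting material
14 | B-allyldiisopinocampheylborane from 12 (not isolated) | C=CCB([C@@H]1C[C@@H]2C[C@H]([C@H]1C)C2(C)C)[C@@H]1C[C@@H]2C[C@H]([C@H]1C)C2(C)C | intermediate
15 | (4S,5E,9Z)-9-[(tert-butyldiphenylsilyloxy)methyl]-10-iodo-5-[(4-methoxybenzyloxy)methyl]deca-1,5,9-trien-4-ol | C=CC[C@H](O)/C(COCc1ccc(OC)cc1)=C/CC/C(CO[Si](c1ccccc1)(c1ccccc1)C(C)(C)C)=C/I | intermediate
16 | ethyl glycolate | CCOC(=O)CO | starting material
17 | ethyl 2-(tert-butyldimethylsilyloxy)acetate | CCOC(=O)CO[Si](C)(C)C(C)(C)C | intermediate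
18 | (1R,2S)-1-[(tert-butyldimethylsilyloxy)methyl]-2-[(2S,3E,7Z)-7-[(tert-butyldiphenylsilyloxy)methyl]-2-hydroxy-8-iodo-3-[(4-methoxybenzyloxy)methyl]octa-3,7-dien-1-yl]cyclopropan-1-ol | I/C=C(CO[Si](c1ccccc1)(c1ccccc1)C(C)(C)C)/CC/C=C(COCc1ccc(OC)cc1)/[C@@H](O)C[C@H]1C[C@]1(O)CO[Si](C)(C)C(C)(C)C | intermediate
19 | (1R,2S)-1-[(tert-butyldimethylsilyloxy)methyl]-2-[(2S,3E,7Z)-7-[(tert-butyldiphenylsilyloxy)methyl]-8-iodo-3-[(4-methoxybenzyloxy)methyl]-2-(triethylsilyloxy)octa-3,7-dien-1-yl]cyclopropan-1-ol (C9 triethylsilyl ether of 18; cyclisation substrate) | I/C=C(CO[Si](c1ccccc1)(c1ccccc1)C(C)(C)C)/CC/C=C(COCc1ccc(OC)cc1)/[C@@H](O[Si](CC)(CC)CC)C[C@H]1C[C@]1(O)CO[Si](C)(C)C(C)(C)C | intermediate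
20 | (7R,9S,1(10)E,4Z)-12-(tert-butyldimethylsilyloxy)-15-(tert-butyldiphenylsilyloxy)-14-(4-methoxybenzyloxy)-9-(triethylsilyloxy)-13-norgermacra-1(10),4-dien-11-one | O=C(CO[Si](C)(C)C(C)(C)C)[C@H]1C[C@H](O[Si](CC)(CC)CC)/C(COCc2ccc(OC)cc2)=C/CC/C(CO[Si](c2ccccc2)(c2ccccc2)C(C)(C)C)=C/C1 | intermediate
21 | (7R,9S,1(10)E,4Z)-12-(tert-butyldimethylsilyloxy)-15-(tert-butyldiphenylsilyloxy)-14-(4-methoxybenzyloxy)-9-(triethylsilyloxy)germacra-1(10),4,11(13)-triene | C=C(CO[Si](C)(C)C(C)(C)C)[C@H]1C[C@H](O[Si](CC)(CC)CC)/C(COCc2ccc(OC)cc2)=C/CC/C(CO[Si](c2ccccc2)(c2ccccc2)C(C)(C)C)=C/C1 | intermediate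
22 | (7R,9S,1(10)E,4Z)-12-(tert-butyldimethylsilyloxy)-15-(tert-butyldiphenylsilyloxy)-9-(triethylsilyloxy)germacra-1(10),4,11(13)-trien-14-ol | C=C(CO[Si](C)(C)C(C)(C)C)[C@H]1C[C@H](O[Si](CC)(CC)CC)/C(CO)=C/CC/C(CO[Si](c2ccccc2)(c2ccccc2)C(C)(C)C)=C/C1 | intermediate
23 | (R)-4-benzyl-3-propionyloxazolidin-2-one | CCC(=O)N1[C@H](Cc2ccccc2)COC1=O | starting material
24 | acetaldehyde | CC=O | starting material
25 | dibutylboron (Z)-enolate of 23 (not isolated) | C/C=C(\OB(CCCC)CCCC)N1[C@H](Cc2ccccc2)COC1=O | intermediate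
26 | (R)-4-benzyl-3-[(2R,3S)-3-hydroxy-2-methylbutanoyl]oxazolidin-2-one | O=C1OC[C@@H](Cc2ccccc2)N1C(=O)[C@H](C)[C@H](C)O | intermediate
27 | (R)-4-benzyl-3-[(2R,3S)-3-(tert-butyldimethylsilyloxy)-2-methylbutanoyl]oxazolidin-2-one | O=C1OC[C@@H](Cc2ccccc2)N1C(=O)[C@H](C)[C@H](C)O[Si](C)(C)C(C)(C)C | intermediate
28 | (2R,3S)-3-(tert-butyldimethylsilyloxy)-2-methylbutanoic acid | OC(=O)[C@H](C)[C@H](C)O[Si](C)(C)C(C)(C)C | intermediate
29 | O-acylisourea from 28 and EDC (not isolated) | CCN=C(NCCCN(C)C)OC(=O)[C@H](C)[C@H](C)O[Si](C)(C)C(C)(C)C | intermediate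
30 | (7R,9S,1(10)E,4Z)-12-(tert-butyldimethylsilyloxy)-14-[(2R,3S)-3-(tert-butyldimethylsilyloxy)-2-methylbutanoyloxy]-15-(tert-butyldiphenylsilyloxy)-9-(triethylsilyloxy)germacra-1(10),4,11(13)-triene | C=C(CO[Si](C)(C)C(C)(C)C)[C@H]1C[C@H](O[Si](CC)(CC)CC)/C(COC(=O)[C@H](C)[C@H](C)O[Si](C)(C)C(C)(C)C)=C/CC/C(CO[Si](c2ccccc2)(c2ccccc2)C(C)(C)C)=C/C1 | intermediate
31 | (7R,9S,1(10)E,4Z)-14-[(2R,3S)-3-(tert-butyldimethylsilyloxy)-2-methylbutanoyloxy]-15-(tert-butyldiphenylsilyloxy)germacra-1(10),4,11(13)-triene-9,12-diol | C=C(CO)[C@H]1C[C@H](O)/C(COC(=O)[C@H](C)[C@H](C)O[Si](C)(C)C(C)(C)C)=C/CC/C(CO[Si](c2ccccc2)(c2ccccc2)C(C)(C)C)=C/C1 | intermediate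
32 | (7R,9S,1(10)E,4Z)-12-acetoxy-14-[(2R,3S)-3-(tert-butyldimethylsilyloxy)-2-methylbutanoyloxy]-15-(tert-butyldiphenylsilyloxy)germacra-1(10),4,11(13)-trien-9-ol | C=C(COC(C)=O)[C@H]1C[C@H](O)/C(COC(=O)[C@H](C)[C@H](C)O[Si](C)(C)C(C)(C)C)=C/CC/C(CO[Si](c2ccccc2)(c2ccccc2)C(C)(C)C)=C/C1 | intermediate
33 | (7R,9S,1(10)E,4Z)-12-acetoxy-14-[(2R,3S)-3-(tert-butyldimethylsilyloxy)-2-methylbutanoyloxy]-15-(tert-butyldiphenylsilyloxy)-9-[(E)-2-methylbut-2-enoyloxy]germacra-1(10),4,11(13)-triene | C=C(COC(C)=O)[C@H]1C[C@H](OC(=O)/C(C)=C/C)/C(COC(=O)[C@H](C)[C@H](C)O[Si](C)(C)C(C)(C)C)=C/CC/C(CO[Si](c2ccccc2)(c2ccccc2)C(C)(C)C)=C/C1 | intermediate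
34 | (7R,9S,1(10)E,4Z)-12-acetoxy-14-[(2R,3S)-3-hydroxy-2-methylbutanoyloxy]-9-[(E)-2-methylbut-2-enoyloxy]germacra-1(10),4,11(13)-trien-15-ol | C=C(COC(C)=O)[C@H]1C[C@H](OC(=O)/C(C)=C/C)/C(COC(=O)[C@H](C)[C@H](C)O)=C/CC/C(CO)=C/C1 | intermediate
35 | CNP0316239.1: (4S,5R,7S,9S,1(10)E)-12-acetoxy-4,5-epoxy-14-[(2R,3S)-3-hydroxy-2-methylbutanoyloxy]-9-[(E)-2-methylbut-2-enoyloxy]germacra-1(10),11(13)-dien-15-ol | C=C(COC(C)=O)[C@H]1C[C@H](OC(=O)/C(C)=C/C)/C(COC(=O)[C@H](C)[C@H](C)O)=C/CC[C@@]2(CO)O[C@@H]2C1 | target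

**Step count and risks**

Total step count: 22. Longest linear sequence: 18 steps (steps 1–7, 9–13 and 17–22).

Steps most likely to fail:

1. Step 11 (ring closure). The alkenylpalladium intermediate may be lost to intermolecular coupling or protodehalogenation before the strained eleven-membered palladacycle forms, the homoenolate may undergo β-hydride elimination instead of reductive elimination, and prolonged heating could epimerise C7 or start a Cope rearrangement of the 1,5-diene. Fallback with known chemistry, setting out from 19 and returning at 20: Et2Zn (THF, then DMSO as co-solvent) converts the cyclopropanol into the ethylzinc ketone homoenolate F1 by opening at C11–C6. This zinc-mediated opening is established for cyclopropanols. F1 is then cyclised under high dilution by Negishi coupling (Pd2(dba)3, SPhos, THF, 40 °C), a reaction class established for primary alkylzincs and alkenyl iodides, to give 20. This separates the C–C cleavage from the palladium cycle and runs at lower temperature.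

2. Step 9 (directed cyclopropanation). The 1,3-induction from the C9 alkoxide may have the opposite sense, so that the C7 epimer becomes the main product; too fast addition of the alkylmagnesium reagent could also start halogen–metal exchange at the alkenyl iodide. Fallback, setting out from 11 and returning at 18: the stereochemical relay is run from the other C9 configuration. Allylation of 11 with the enantiomeric allylborane F2 (from (+)-B-methoxydiisopinocampheylborane and 13) should give the (4R)-alcohol F3. The same directed Kulinkovich reaction with 17 should then give the (7S,9R)-cyclopropanol F4. Mitsunobu inversion at C9 (4-nitrobenzoic acid, PPh3, DIAD) gives the (9S)-4-nitrobenzoate F5, and methanolysis (K2CO3, MeOH) returns 18.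

3. Step 22 (epoxidation). The (Z)-2,3-disubstituted allylic alcohol sits inside the ring, so the reaction may be slow or show poor facial selectivity if the ring conformation opposes the tartrate complex, and the Lewis-acidic titanium could open the product epoxide transannularly. Fallback, setting out from 34 and returning at 35: Shi epoxidation with the D-fructose-derived ketone catalyst (KHSO5, K2CO3, MeCN/dimethoxymethane/H2O, 0 °C). Here a chiral dioxirane, not hydroxyl direction, selects the face. Treating C3–C4=C5–C6 as the trans-olefin unit of a trisubstituted alkene, the spiro transition-state model predicts the same (4S,5R)-epoxide, and C4=C5 is the most electron-rich alkene of 34. No new compound is formed on the way.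

Further compounds
F1 | step 11 | ethylzinc homoenolate: ethyl{(2R,4S,5E,9Z)-9-[(tert-butyldiphenylsilyloxy)methyl]-2-[2-(tert-butyldimethylsilyloxy)acetyl]-10-iodo-5-[(4-methoxybenzyloxy)methyl]-4-(triethylsilyloxy)deca-5,9-dien-1-yl}zinc | CC[Zn]C[C@H](C[C@H](O[Si](CC)(CC)CC)/C(COCc1ccc(OC)cc1)=C/CC/C(CO[Si](c1ccccc1)(c1ccccc1)C(C)(C)C)=C/I)C(=O)CO[Si](C)(C)C(C)(C)C
F2 | step 9 | enantiomeric B-allyldiisopinocampheylborane (from (−)-α-pinene; not isolated) | C=CCB([C@H]1C[C@H]2C[C@@H]([C@@H]1C)C2(C)C)[C@H]1C[C@H]2C[C@@H]([C@@H]1C)C2(C)C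
F3 | step 9 | (4R,5E,9Z)-9-[(tert-butyldiphenylsilyloxy)methyl]-10-iodo-5-[(4-methoxybenzyloxy)methyl]deca-1,5,9-trien-4-ol | C=CC[C@@H](O)/C(COCc1ccc(OC)cc1)=C/CC/C(CO[Si](c1ccccc1)(c1ccccc1)C(C)(C)C)=C/I
F4 | step 9 | (1R,2S)-1-[(tert-butyldimethylsilyloxy)methyl]-2-[(2R,3E,7Z)-7-[(tert-butyldiphenylsilyloxy)methyl]-2-hydroxy-8-iodo-3-[(4-methoxybenzyloxy)methyl]octa-3,7-dien-1-yl]cyclopropan-1-ol | I/C=C(CO[Si](c1ccccc1)(c1ccccc1)C(C)(C)C)/CC/C=C(COCc1ccc(OC)cc1)/[C@H](O)C[C@H]1C[C@]1(O)CO[Si](C)(C)C(C)(C)C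
F5 | step 9 | (9S)-4-nitrobenzoate of 18 (ester on the C9 oxygen; cyclopropanol free) | I/C=C(CO[Si](c1ccccc1)(c1ccccc1)C(C)(C)C)/CC/C=C(COCc1ccc(OC)cc1)/[C@@H](OC(=O)c1ccc(cc1)[N+](=O)[O-])C[C@H]1C[C@]1(O)CO[Si](C)(C)C(C)(C)C
F0 | step 22 | none | none
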